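**Plan**

Retrosynthesis: remove the two epoxide oxygens (C1–O–C10, C4–O–C5), the C13 acetate and the C8 ester C–O bond; cut C7–C8 of the ten-membered ring to a C7 vinyl iodide and a C8 aldehyde; cut the butenolide at O–C6 and C11–C12 to an allenoate made from a propargylic carbonate and CO; cut C6–C7 to a C6 enal and a propargyl ether; the enal comes from geranyl acetate with C8 added by methylenation and hydroboration.
Forward: acyclic C6–C8 chain (steps 1–6), C6–C7 alkynylation (step 8), butenolide ring by iodolactonisation (step 11), ten-membered carbocycle by C7–C8 closure (step 14), C8 ester, C13 acetate, then both epoxides (step 21).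
Stereochemistry: C6 from a catalyst-controlled alkynylation, carried centre to axis to centre through the allenoate; C8 from C6 by 1,3-induction in the ring closure; C1, C10, C4 and C5 by peripheral epoxidation of the E,E-diene; C2′ from (R)-2-methylglycidol.
Enabling feature: C7 is the β-carbon of the butenolide ring (O–C12(=O)–C11=C7–C6) and C8 is the adjacent oxygen-bearing carbon of the carbocycle C1–C10, so C7–C8 is an alkenyl-metal/aldehyde junction one atom away from the C6 stereocentre.

Key step: step 14

Remark on notation: germacrane numbering is used for all chain and ring carbons (C6 lactone carbinol, C7=C11 butenolide alkene, C12 lactone carbonyl, C13 oxygenated methylene). TBS = tert-butyldimethylsilyl, TBDPS = tert-butyldiphenylsilyl, TES = triethylsilyl. The C6 descriptor changes (R in 15–27, S in 28) only through CIP priorities; the spatial arrangement set in step 11 is kept to the end.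
Assumption: (R,R)-ProPhenol is taken as the ligand antipode that sends the alkynylzinc to the Re face of enal 9 (giving 6S); if the sense is the reverse, (S,S)-ProPhenol is used and nothing else changes.

**Route**

Step 1
Reactants: 1 geranyl acetate
Product: 2 (2E,6E)-8-hydroxy-3,7-dimethylocta-2,6-dien-1-yl acetate
Conditions: SeO2 (cat.), t-BuOOH, salicylic acid (cat.), CH2Cl2, rt
Reagents that add atoms: selenium dioxide (oxygen carrier), O=[Se]=O; tert-butyl hydroperoxide, CC(C)(C)OO
Why: Riley allylic oxidation (ene reaction then 2,3-sigmatropic shift) attacks the E-methyl of the terminal trisubstituted alkene and gives the E-allylic alcohol, while the acetate-deactivated C2=C3 alkene is left alone; any over-oxidised aldehyde converges in step 2.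

Step 2
Reactants: 2 (2E,6E)-8-hydroxy-3,7-dimethylocta-2,6-dien-1-yl acetate
Product: 3 (2E,6E)-3,7-dimethyl-8-oxoocta-2,6-dien-1-yl acetate
Conditions: MnO2, CH2Cl2, rt
Reagents that add atoms: none
Why: Heterogeneous MnO2 oxidation is specific for allylic alcohols and gives the E-enal without touching the acetate.

Step 3
Reactants: 3 (2E,6E)-3,7-dimethyl-8-oxoocta-2,6-dien-1-yl acetate
Product: 4 (2E,6E)-3,7-dimethylnona-2,6,8-trien-1-yl acetate
Conditions: Ph3PCH3Br, KN(SiMe3)2, THF, −78 to 0 °C (1.05 equiv ylide)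
Reagents that add atoms: methyltriphenylphosphonium bromide, C[P+](c1ccccc1)(c1ccccc1)c1ccccc1.[Br-]
Why: Wittig methylenation adds the carbon that becomes C8; the unstabilised ylide reacts with the aldehyde much faster than with the acetate at low temperature and the existing E-alkenes are not involved.

Step 4
Reactants: 4 (2E,6E)-3,7-dimethylnona-2,6,8-trien-1-yl acetate
Product: 7 (2E,6E)-3,7-dimethylnona-2,6-diene-1,9-diol, via B-alkyl-9-BBN adduct 5 (not isolated), via hydroxy acetate 6 (not isolated)
Conditions: 9-BBN, THF, 0 °C to rt; then NaOH (3 M aq), H2O2 (30%), EtOH, 0 to 50 °C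
Reagents that add atoms: hydrogen peroxide, OO
Why: Brown hydroboration–oxidation: 9-BBN places boron on the unhindered terminal carbon of the vinyl group and ignores the trisubstituted alkenes, and the alkaline peroxide work-up gives the primary alcohol and saponifies the acetate in the same pot.

Step 5
Reactants: 7 (2E,6E)-3,7-dimethylnona-2,6-diene-1,9-diol
Product: 8 (2E,6E)-9-hydroxy-3,7-dimethylnona-2,6-dienal
Conditions: MnO2, CH2Cl2, rt
Reagents that add atoms: none
Why: MnO2 oxidises only the allylic alcohol (C6) and leaves the homoallylic primary alcohol (C8–OH), with the E-enal geometry retained.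

Step 6
Reactants: 8 (2E,6E)-9-hydroxy-3,7-dimethylnona-2,6-dienal
Product: 9 (2E,6E)-9-(TBS-oxy)-3,7-dimethylnona-2,6-dienal
Conditions: TBSCl, imidazole, CH2Cl2, 0 °C to rt
Reagents that add atoms: tert-butyldimethylsilyl chloride, CC(C)(C)[Si](C)(C)Cl
Why: Standard imidazole-promoted silylation of a primary alcohol; the enal is inert to these conditions.

Step 7
Reactants: 10 propargyl alcohol
Product: 11 tert-butyl(diphenyl)(prop-2-yn-1-yloxy)silane
Conditions: TBDPSCl, imidazole, CH2Cl2, 0 °C to rt
Reagents that add atoms: tert-butyldiphenylsilyl chloride, CC(C)(C)[Si](Cl)(c1ccccc1)c1ccccc1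
Why: Standard silylation; the bulky, non-leaving, weakly nucleophilic TBDPS ether at C13 is chosen because it will not ionise under palladium in step 10 and will not compete as a nucleophile in step 11.

Step 8
Reactants: 9 (2E,6E)-9-(TBS-oxy)-3,7-dimethylnona-2,6-dienal; 11 tert-butyl(diphenyl)(prop-2-yn-1-yloxy)silane
Product: 12 (4S,5E,9E)-12-(TBS-oxy)-1-(TBDPS-oxy)-6,10-dimethyldodeca-5,9-dien-2-yn-4-ol (6S carbinol)
Conditions: Me2Zn (3 equiv), (R,R)-ProPhenol (20 mol %), Ph3PO (40 mol %), 11 (3 equiv), toluene, 4 °C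
Reagents that add atoms: none
Why: Catalytic asymmetric alkynylation of an α,β-unsaturated aldehyde by an alkynylzinc held in a dinuclear zinc–ProPhenol complex forms C6–C7; the chiral catalyst delivers the alkyne to the Re face of the enal and so sets 6S.

Step 9
Reactants: 12 (6S) enynol
Product: 13 (4S,5E,9E)-12-(TBS-oxy)-1-(TBDPS-oxy)-6,10-dimethyldodeca-5,9-dien-2-yn-4-yl methyl carbonate
Conditions: ClCO2Me, pyridine, DMAP (cat.), CH2Cl2, 0 °C
Reagents that add atoms: methyl chloroformate, COC(=O)Cl
Why: O-acylation to the carbonate proceeds with retention at C6 and gives a leaving group that is stable to isolation yet ionised by zerovalent palladium under neutral conditions.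

Step 10
Reactants: 13 propargylic methyl carbonate
Product: 14 methyl (aR,5E,9E)-12-(TBS-oxy)-2-[(TBDPS-oxy)methyl]-6,10-dimethyldodeca-2,3,5,9-tetraenoate
Conditions: Pd(PPh3)4 (5 mol %), CO (1 atm), MeOH/THF, 0 °C to rt
Reagents that add atoms: carbon monoxide, [C-]#[O+]; methanol, CO
Why: Palladium-catalysed carbonylative SN2′ substitution of a propargylic carbonate: zerovalent palladium attacks C11 anti to the leaving group to give an allenylpalladium, CO insertion and methanolysis give the 2,3-dienoate, so the 6S centre is translated into the aR axis (centre-to-axis transfer).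

Step 11
Reactants: 14 (aR)-allenoate
Product: 15 (5R)-4-iodo-3-[(TBDPS-oxy)methyl]-5-[(1E,5E)-8-(TBS-oxy)-2,6-dimethylocta-1,5-dien-1-yl]furan-2(5H)-one
Conditions: I2 (2 equiv), MeCN/H2O (15:1), 0 °C to rt, dark; Na2S2O3 work-up
Reagents that add atoms: iodine, II
Why: Iodolactonisation of a 2,3-allenoate: iodine adds to the central carbon C7 of the remote C6=C7 bond and the ester carbonyl oxygen closes on C6 (5-endo) in the plane of the C11 substituents with loss of the methyl group as iodomethane, so the aR axis decides which of H6 and C5 lies above that plane and gives 6R (axis-to-centre transfer).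

Step 12
Reactants: 15 silyl-protected iodobutenolide
Product: 16 (5R)-5-[(1E,5E)-8-hydroxy-2,6-dimethylocta-1,5-dien-1-yl]-4-iodo-3-[(TBDPS-oxy)methyl]furan-2(5H)-one
Conditions: PPTS (0.2 equiv), MeOH, rt
Reagents that add atoms: none
Why: Acid-catalysed methanolysis removes the primary TBS ether far faster than the primary TBDPS ether, and the iodobutenolide and the alkenes are inert to PPTS.

Step 13
Reactants: 16 primary alcohol
Product: 17 (5R)-5-[(1E,5E)-2,6-dimethyl-8-oxoocta-1,5-dien-1-yl]-4-iodo-3-[(TBDPS-oxy)methyl]furan-2(5H)-one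
Conditions: Dess–Martin periodinane, NaHCO3, CH2Cl2, 0 °C to rt; used at once
Reagents that add atoms: none
Why: Dess–Martin oxidation under bicarbonate buffer gives the β,γ-unsaturated aldehyde without moving the C1=C10 double bond into conjugation and without base that could epimerise C6.

Step 14
Reactants: 17 C7-iodo C8-aldehyde
Product: 18 (6R,8S)-8-hydroxy-13-(TBDPS-oxy)germacra-1(10)E,4E,7(11)-trien-12,6-olide
Conditions: CrCl2 (10 equiv), NiCl2 (0.1 equiv), degassed DMSO/THF (3:1), 0.003 M, slow addition of 17 over 10 h, rt; aqueous NH4Cl work-up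
Reagents that add atoms: none
Why: Nozaki–Hiyama–Kishi reaction: CrCl2 reduces NiCl2 to zerovalent nickel, which inserts into the C7–I bond of the β-iodobutenolide; the alkenyl group passes to trivalent chromium and the alkenylchromium adds to the C8 aldehyde. The closest known reaction type is the nickel/chromium-mediated vinyl iodide–aldehyde macrocyclisation used for ten-membered and larger carbocycles. The ten-membered ring C1–C10 closes by 10-exo-trig addition to the aldehyde carbonyl, whose oxygen stays outside the ring. The new centre C8 is set by C6 across the flat butenolide (1,3-relay): allylic strain against the C13 methylene turns H8 into the butenolide plane, C5 fixes the tether on one face of that plane, and of the two arrangements left the one with the chromium-bound oxygen on the outer α side is expected to be favoured and gives 8S; this preference is a prediction, not a certainty. The step needs addition to the aldehyde only, which the low basicity of the alkenylchromium secures against lactone, silyl ether and the enolisable skipped aldehyde, and ring closure over oligomerisation, which high dilution and the few rotatable bonds between the two E-alkenes and the planar butenolide secure.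

Step 15
Reactants: 19 (R)-2-methylglycidol
Product: 20 (2R)-3-chloro-2-methylpropane-1,2-diol
Conditions: LiCl, AcOH, THF, rt
Reagents that add atoms: lithium chloride, [Li+].[Cl-]
Why: Halide opening of an epoxide: chloride attacks the unsubstituted epoxide carbon by SN2, so the tertiary C–O bond and its configuration are kept.

Step 16
Reactants: 20 (2R)-3-chloro-2-methylpropane-1,2-diol
Product: 21 (2R)-3-chloro-2-hydroxy-2-methylpropanoic acid
Conditions: TEMPO (cat.), NaClO2, NaOCl (cat.), MeCN/phosphate buffer pH 6.7, 35 °C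
Reagents that add atoms: sodium chlorite, [Na+].[O-]Cl=O
Why: TEMPO-catalysed chlorite oxidation takes the primary alcohol through the aldehyde to the acid near neutral pH; the tertiary alcohol cannot be oxidised and the stereocentre has no α-hydrogen.

Step 17
Reactants: 21 (2R)-3-chloro-2-hydroxy-2-methylpropanoic acid
Product: 23 (2R)-3-chloro-2-methyl-2-(TES-oxy)propanoic acid, via bis-silyl derivative 22 (not isolated)
Conditions: TESOTf (2.3 equiv), 2,6-lutidine, CH2Cl2, 0 °C; then K2CO3 (cat.), MeOH/H2O, 0 °C, pH 5 work-up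
Reagents that add atoms: triethylsilyl triflate, CC[Si](CC)(CC)OS(=O)(=O)C(F)(F)F
Why: Silylation of both OH groups followed by selective solvolysis of the labile silyl ester leaves the tertiary TES ether, which prevents self-acylation in step 18.

Step 18
Reactants: 18 macrocyclic C8 alcohol; 23 (2R)-3-chloro-2-methyl-2-(TES-oxy)propanoic acid
Product: 25 (6R,8S)-8-[(2R)-3-chloro-2-methyl-2-(TES-oxy)propanoyloxy]-13-(TBDPS-oxy)germacra-1(10)E,4E,7(11)-trien-12,6-olide, via mixed anhydride 24 (not isolated)
Conditions: 23 (2 equiv), 2,4,6-trichlorobenzoyl chloride, Et3N, toluene, rt; then 18, DMAP, toluene, rt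
Reagents that add atoms: none
Why: Yamaguchi esterification: DMAP attacks the mixed anhydride at the aliphatic carbonyl and the acylpyridinium esterifies the hindered secondary C8 alcohol with retention at C8; the acid has no α-hydrogen, so it can neither epimerise nor lose HCl.

Step 19
Reactants: 25 bis-silyl ester
Product: 26 (6R,8S)-8-[(2R)-3-chloro-2-hydroxy-2-methylpropanoyloxy]-13-hydroxygermacra-1(10)E,4E,7(11)-trien-12,6-olide
Conditions: HF·pyridine, excess pyridine, THF, 0 °C to rt
Reagents that add atoms: none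
Why: Buffered fluoride desilylation cleaves the tertiary TES and the primary TBDPS ethers without base, so the chlorohydrin cannot close to an epoxide and the pyridine buffer protects the acid-sensitive diene.

Step 20
Reactants: 26 diol
Product: 27 (6R,8S)-13-acetoxy-8-[(2R)-3-chloro-2-hydroxy-2-methylpropanoyloxy]germacra-1(10)E,4E,7(11)-trien-12,6-olide
Conditions: Ac2O (1.5 equiv), pyridine, CH2Cl2, 0 °C
Reagents that add atoms: acetic anhydride, CC(=O)OC(C)=O
Why: Acetylation without DMAP is selective for the primary allylic C13 alcohol over the hindered tertiary α-hydroxy ester.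

Step 21
Reactants: 27 E,E-diene
Product: 28 CNP0255009.1, (1R,4R,5R,6S,8S,10R)-13-acetoxy-8-[(2R)-3-chloro-2-hydroxy-2-methylpropanoyloxy]-1,10:4,5-diepoxygermacr-7(11)-en-12,6-olide
Conditions: mCPBA (2.3 equiv), NaHCO3, CH2Cl2, 0 °C
Reagents that add atoms: 3-chloroperoxybenzoic acid, OOC(=O)c1cccc(Cl)c1
Why: Prilezhaev epoxidation: both trisubstituted E-alkenes stand roughly perpendicular to the mean ring plane, so the peracid can reach only their outer faces; allylic strain between C15 and H6 orients C4=C5 and the crown conformer with C14 and C15 syn orients C1=C10, which gives the 4α,5β- and 1β,10α-epoxides (4R,5R,1R,10R), while the electron-poor butenolide alkene does not react and the buffer suppresses transannular opening.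

**Compound list**

1 | geranyl acetate, (2E)-3,7-dimethylocta-2,6-dien-1-yl acetate | CC(=O)OC/C=C(C)/CCC=C(C)C | starting material
2 | (2E,6E)-8-hydroxy-3,7-dimethylocta-2,6-dien-1-yl acetate | CC(=O)OC/C=C(C)/CC/C=C(C)/CO | intermediate
3 | (2E,6E)-3,7-dimethyl-8-oxoocta-2,6-dien-1-yl acetate | CC(=O)OC/C=C(C)/CC/C=C(C)/C=O | intermediate
4 | (2E,6E)-3,7-dimethylnona-2,6,8-trien-1-yl acetate | CC(=O)OC/C=C(C)/CC/C=C(C)/C=C | intermediate
5 | (2E,6E)-9-(9-borabicyclo[3.3.1]nonan-9-yl)-3,7-dimethylnona-2,6-dien-1-yl acetate | CC(=O)OC/C=C(C)/CC/C=C(C)/CCB1C2CCCC1CCC2 | intermediate (not isolated)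
6 | (2E,6E)-9-hydroxy-3,7-dimethylnona-2,6-dien-1-yl acetate | CC(=O)OC/C=C(C)/CC/C=C(C)/CCO | intermediate (not isolated)
7 | (2E,6E)-3,7-dimethylnona-2,6-diene-1,9-diol | OC/C=C(C)/CC/C=C(C)/CCO | intermediate
8 | (2E,6E)-9-hydroxy-3,7-dimethylnona-2,6-dienal | O=C/C=C(C)/CC/C=C(C)/CCO | intermediate
9 | (2E,6E)-9-(TBS-oxy)-3,7-dimethylnona-2,6-dienal | O=C/C=C(C)/CC/C=C(C)/CCO[Si](C)(C)C(C)(C)C | intermediate
10 | propargyl alcohol | OCC#C | starting material
11 | tert-butyl(diphenyl)(prop-2-yn-1-yloxy)silane | C#CCO[Si](c1ccccc1)(c1ccccc1)C(C)(C)C | intermediate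
12 | (4S,5E,9E)-12-(TBS-oxy)-1-(TBDPS-oxy)-6,10-dimethyldodeca-5,9-dien-2-yn-4-ol | CC(C)(C)[Si](C)(C)OCC/C(C)=C/CC/C(C)=C/[C@H](O)C#CCO[Si](c1ccccc1)(c1ccccc1)C(C)(C)C | intermediate
13 | (4S,5E,9E)-12-(TBS-oxy)-1-(TBDPS-oxy)-6,10-dimethyldodeca-5,9-dien-2-yn-4-yl methyl carbonate | CC(C)(C)[Si](C)(C)OCC/C(C)=C/CC/C(C)=C/[C@H](OC(=O)OC)C#CCO[Si](c1ccccc1)(c1ccccc1)C(C)(C)C | intermediate
14 | methyl (aR,5E,9E)-12-(TBS-oxy)-2-[(TBDPS-oxy)methyl]-6,10-dimethyldodeca-2,3,5,9-tetraenoate | COC(=O)C(CO[Si](c1ccccc1)(c1ccccc1)C(C)(C)C)=[C@]=C([H])/C=C(C)/CC/C=C(C)/CCO[Si](C)(C)C(C)(C)C | intermediate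
15 | (5R)-4-iodo-3-[(TBDPS-oxy)methyl]-5-[(1E,5E)-8-(TBS-oxy)-2,6-dimethylocta-1,5-dien-1-yl]furan-2(5H)-one | O=C1O[C@H](/C=C(C)/CC/C=C(C)/CCO[Si](C)(C)C(C)(C)C)C(I)=C1CO[Si](c2ccccc2)(c2ccccc2)C(C)(C)C | intermediate
16 | (5R)-5-[(1E,5E)-8-hydroxy-2,6-dimethylocta-1,5-dien-1-yl]-4-iodo-3-[(TBDPS-oxy)methyl]furan-2(5H)-one | O=C1O[C@H](/C=C(C)/CC/C=C(C)/CCO)C(I)=C1CO[Si](c2ccccc2)(c2ccccc2)C(C)(C)C | intermediate
17 | (5R)-5-[(1E,5E)-2,6-dimethyl-8-oxoocta-1,5-dien-1-yl]-4-iodo-3-[(TBDPS-oxy)methyl]furan-2(5H)-one | O=C1O[C@H](/C=C(C)/CC/C=C(C)/CC=O)C(I)=C1CO[Si](c2ccccc2)(c2ccccc2)C(C)(C)C | intermediate (key-step precursor)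
18 | (6R,8S)-8-hydroxy-13-(TBDPS-oxy)germacra-1(10)E,4E,7(11)-trien-12,6-olide (8α-OH, H6 and H8 both β) | CC(C)(C)[Si](c3ccccc3)(c3ccccc3)OCC1=C2[C@@H](O)C/C(C)=C/CC/C(C)=C/[C@H]2OC1=O | intermediate (key-step product)
19 | (R)-2-methylglycidol, [(2R)-2-methyloxiran-2-yl]methanol | OC[C@@]1(C)OC1 | starting material
20 | (2R)-3-chloro-2-methylpropane-1,2-diol | OC[C@@](C)(O)CCl | intermediate
21 | (2R)-3-chloro-2-hydroxy-2-methylpropanoic acid | OC(=O)[C@@](C)(O)CCl | intermediate
22 | triethylsilyl (2R)-3-chloro-2-methyl-2-(TES-oxy)propanoate | CC[Si](CC)(CC)OC(=O)[C@@](C)(O[Si](CC)(CC)CC)CCl | intermediate (not isolated)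
23 | (2R)-3-chloro-2-methyl-2-(TES-oxy)propanoic acid | OC(=O)[C@@](C)(O[Si](CC)(CC)CC)CCl | intermediate
24 | (2R)-3-chloro-2-methyl-2-(TES-oxy)propanoic 2,4,6-trichlorobenzoic anhydride | O=C(OC(=O)[C@@](C)(O[Si](CC)(CC)CC)CCl)c1c(Cl)cc(Cl)cc1Cl | intermediate (not isolated)
25 | (6R,8S)-8-[(2R)-3-chloro-2-methyl-2-(TES-oxy)propanoyloxy]-13-(TBDPS-oxy)germacra-1(10)E,4E,7(11)-trien-12,6-olide | CC(C)(C)[Si](c3ccccc3)(c3ccccc3)OCC1=C2[C@@H](OC(=O)[C@@](C)(O[Si](CC)(CC)CC)CCl)C/C(C)=C/CC/C(C)=C/[C@H]2OC1=O | intermediate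
26 | (6R,8S)-8-[(2R)-3-chloro-2-hydroxy-2-methylpropanoyloxy]-13-hydroxygermacra-1(10)E,4E,7(11)-trien-12,6-olide | OCC1=C2[C@@H](OC(=O)[C@@](C)(O)CCl)C/C(C)=C/CC/C(C)=C/[C@H]2OC1=O | intermediate
27 | (6R,8S)-13-acetoxy-8-[(2R)-3-chloro-2-hydroxy-2-methylpropanoyloxy]germacra-1(10)E,4E,7(11)-trien-12,6-olide | CC(=O)OCC1=C2[C@@H](OC(=O)[C@@](C)(O)CCl)C/C(C)=C/CC/C(C)=C/[C@H]2OC1=O | intermediate
28 | CNP0255009.1, (1R,4R,5R,6S,8S,10R)-13-acetoxy-8-[(2R)-3-chloro-2-hydroxy-2-methylpropanoyloxy]-1,10:4,5-diepoxygermacr-7(11)-en-12,6-olide | CC(=O)OCC1=C2[C@@H](OC(=O)[C@@](C)(O)CCl)C[C@@]3(C)O[C@@H]3CC[C@@]3(C)O[C@@H]3[C@H]2OC1=O | target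

**Count and risks**

Total steps: 21. Longest linear sequence: 17 (steps 1–6, 8–14, 18–21); steps 7 and 15–17 are side branches.

The three steps most likely to fail:

1. Step 10. Stereochemical fidelity may be lost in the carbonylative substitution: the allenylpalladium intermediate can be epimerised by a second zerovalent palladium, or the carbonate can ionise toward the allyl terminus, so the axis arrives with eroded purity. Fallback (classical resolution in place of chirality transfer), setting out from 14 of eroded axial purity and returning at 15: saponification (LiOH, THF/H2O, 0 °C) gives (aR)-allenoic acid F1 together with its antipode; treatment with 1-phenylethylamine of the appropriate handedness and fractional crystallisation separates the 1-phenylethylammonium salt F2 of the aR acid from its diastereomer; acidification and iodolactonisation of the free acid (I2, NaHCO3, MeCN, 0 °C) give 15.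

2. Step 14. The aldehyde may be attacked through the other diastereomeric transition state (poor facial selectivity at C8), or oligomerise instead of cyclising. Fallback (oxidation then reagent-controlled reduction), setting out from 17 and returning at 18: cyclisation as in step 14 gives the 8-epi carbinol F3, alone or mixed with 18; Dess–Martin oxidation of the mixture gives 8-oxo enone F4; Corey–Bakshi–Shibata reduction with (R)-2-methyl-CBS-oxazaborolidine and catecholborane (toluene, −78 °C) delivers hydride under reagent control to give the 8S alcohol 18.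

3. Step 21. The peracid may attack C1=C10 on the face exposed in a minor ring conformer (C14 turned to the α side), or the first-formed epoxide may be opened transannularly by the remaining alkene under trace acid. Fallback (reagent-controlled epoxidation at the protected stage with a reordered endgame), setting out from 25 and returning at 28: Shi epoxidation (D-fructose-derived ketone catalyst, KHSO5 as 2KHSO5·KHSO4·K2SO4, K2CO3, Bu4NHSO4, MeCN/dimethoxymethane/aqueous buffer, 0 °C), which gives R,R epoxides from trisubstituted E-alkenes and is therefore matched to both sites, gives silyl-protected bis-epoxide F5; TBAF buffered with AcOH (THF, 0 °C) removes both silyl groups to give bis-epoxide diol F6; Ac2O and pyridine acetylate the primary C13 alcohol to give 28.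

Further compounds
F1 | step 10 | (aR,5E,9E)-12-(TBS-oxy)-2-[(TBDPS-oxy)methyl]-6,10-dimethyldodeca-2,3,5,9-tetraenoic acid | OC(=O)C(CO[Si](c1ccccc1)(c1ccccc1)C(C)(C)C)=[C@]=C([H])/C=C(C)/CC/C=C(C)/CCO[Si](C)(C)C(C)(C)C
F2 | step 10 | 1-phenylethylammonium salt of acid F1 (amine stereochemistry not shown) | [O-]C(=O)C(CO[Si](c1ccccc1)(c1ccccc1)C(C)(C)C)=[C@]=C([H])/C=C(C)/CC/C=C(C)/CCO[Si](C)(C)C(C)(C)C.CC([NH3+])c1ccccc1
F3 | step 14 | (6R,8R)-8-hydroxy-13-(TBDPS-oxy)germacra-1(10)E,4E,7(11)-trien-12,6-olide | CC(C)(C)[Si](c3ccccc3)(c3ccccc3)OCC1=C2[C@H](O)C/C(C)=C/CC/C(C)=C/[C@H]2OC1=O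
F4 | step 14 | (6R)-8-oxo-13-(TBDPS-oxy)germacra-1(10)E,4E,7(11)-trien-12,6-olide | CC(C)(C)[Si](c3ccccc3)(c3ccccc3)OCC1=C2C(=O)C/C(C)=C/CC/C(C)=C/[C@H]2OC1=O
F5 | step 21 | (1R,4R,5R,6S,8S,10R)-8-[(2R)-3-chloro-2-methyl-2-(TES-oxy)propanoyloxy]-13-(TBDPS-oxy)-1,10:4,5-diepoxygermacr-7(11)-en-12,6-olide | CC(C)(C)[Si](c4ccccc4)(c4ccccc4)OCC1=C2[C@@H](OC(=O)[C@@](C)(O[Si](CC)(CC)CC)CCl)C[C@@]3(C)O[C@@H]3CC[C@@]3(C)O[C@@H]3[C@H]2OC1=O
F6 | step 21 | (1R,4R,5R,6S,8S,10R)-8-[(2R)-3-chloro-2-hydroxy-2-methylpropanoyloxy]-13-hydroxy-1,10:4,5-diepoxygermacr-7(11)-en-12,6-olide | OCC1=C2[C@@H](OC(=O)[C@@](C)(O)CCl)C[C@@]3(C)O[C@@H]3CC[C@@]3(C)O[C@@H]3[C@H]2OC1=O
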